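**Retrosynthetic overview**
- The ten-membered ring is closed last, by ring-closing metathesis at C5=C6 of a triene that already carries ring A, both ester groups and the butenolide.
- The butenolide is made by forming the C7–O bond: a gold-catalysed cyclisation of a tert-butyl (Z)-2-en-4,5-dienoate, ester oxygen onto the allene, which also sets C7.
- The dienoate comes from a ring-A aldehyde through a β-keto ester (Roskamp), its (Z)-enol triflate and an allenyl Stille coupling.
- Ring A with C1, C2, C10 and C14 comes from (S)-carvone: α′-formylation and methylation (C1), Criegee rearrangement (isopropenyl to the C14 acetate), alkyl addition (C2), then epoxidation, Wharton transposition and Claisen rearrangement (C10, C11=C12).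
- Ring order: ring A (carvone), then the butenolide, then the ten-membered ring.

Assumption: atom labels such as C2, C7, C10 or C14 in the Why lines follow the briarane numbering of the target (C1 quaternary ring-fusion carbon, C2 propionate carbon, C5=C6 ring alkene, C7 lactone CH–O, C8=C17 butenolide alkene, C19 lactone C=O, C10 ring-fusion CH, C11=C12 ring-A alkene, C14 acetate carbon).
Assumption: compounds 1, 7, 16 and 20 are bought.

**Step 1**
Reactants: 1 (S)-(+)-carvone
Product: 3 (5R,6Z)-6-(hydroxymethylidene)-2-methyl-5-(prop-1-en-2-yl)cyclohex-2-en-1-one, via lithium dienolate 2 (not isolated)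
Conditions: LiN(iPr)2, THF, −78 °C; CF3CH2OCHO, −78 → 0 °C; aq. HCl
Reagents that add atoms: 2,2,2-trifluoroethyl formate, O=COCC(F)(F)F
Why: Kinetic α′-deprotonation of the enone gives the cross-conjugated dienolate, which is C-formylated by the activated formate (Claisen-type formylation), leaving the carvone stereocentre (later C14) untouched.

**Step 2**
Reactants: 3 (5R,6Z)-6-(hydroxymethylidene)-2-methyl-5-(prop-1-en-2-yl)cyclohex-2-en-1-one
Product: 4 (1R,6R)-1,3-dimethyl-2-oxo-6-(prop-1-en-2-yl)cyclohex-3-ene-1-carbaldehyde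
Conditions: MeI, K2CO3, acetone, 25 °C
Reagents that add atoms: iodomethane, CI
Why: C-alkylation of the β-keto aldehyde enolate occurs anti to the neighbouring isopropenyl group, so the quaternary centre C1 is set with methyl trans and formyl cis to the future C14 oxygen.

**Step 3**
Reactants: 4 (1R,6R)-1,3-dimethyl-2-oxo-6-(prop-1-en-2-yl)cyclohex-3-ene-1-carbaldehyde
Product: 6 (1S,2R)-2-formyl-2,4-dimethyl-3-oxocyclohex-4-en-1-yl acetate, via methoxy hydroperoxide 5 (not isolated)
Conditions: O3, CH2Cl2/MeOH, −78 °C; then Ac2O, Et3N, DMAP (cat.), CH2Cl2, 0 → 25 °C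
Reagents that add atoms: ozone, [O-][O+]=O
Why: Ozone cleaves the electron-rich isopropenyl group selectively (the enone alkene is deactivated), and the peracetate of the methoxy hydroperoxide undergoes Criegee rearrangement with retention at the migrating carbon, turning the isopropenyl group directly into the C14 acetate of the target.

**Step 4**
Reactants: 6 (1S,2R)-2-formyl-2,4-dimethyl-3-oxocyclohex-4-en-1-yl acetate; 7 4-bromo-2-methylbut-1-ene
Product: 10 (1S,2S)-2-[(1S)-1-hydroxy-4-methylpent-4-en-1-yl]-2,4-dimethyl-3-oxocyclohex-4-en-1-yl acetate, via Grignard reagent 8 (not isolated), via alkyltitanium reagent 9 (not isolated)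
Conditions: 7, Mg, Et2O, 35 °C; Ti(OiPr)4 (4 equiv), (S)-3-(3,5-diphenylphenyl)-H8-BINOL (5 mol %), CH2Cl2, −78 → 0 °C; then 6, 0 °C; aq. NH4Cl
Reagents that add atoms: none
Why: Catalytic asymmetric alkyl transfer from a Grignard-derived alkyltitanium (titanium–BINOLate catalysis) attacks only the aldehyde, and the (S)-ligand delivers the alkyl group to the Si face, setting C2 as S (1,3-anti to the C14 oxygen), the same sense as the non-chelated dipole-minimised addition.

**Step 5**
Reactants: 10 (1S,2S)-2-[(1S)-1-hydroxy-4-methylpent-4-en-1-yl]-2,4-dimethyl-3-oxocyclohex-4-en-1-yl acetate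
Product: 11 (1S)-1-[(1S,6S)-6-(acetyloxy)-1,3-dimethyl-2-oxocyclohex-3-en-1-yl]-4-methylpent-4-en-1-yl propanoate
Conditions: (EtCO)2O, Sc(OTf)3 (2 mol %), MeCN, −20 °C
Reagents that add atoms: propanoic anhydride, CCC(=O)OC(=O)CC
Why: Lewis-acid-catalysed acylation of the hindered secondary alcohol installs the propionate of the target without base, which avoids 1,3-acetyl migration and retro-aldol cleavage.

**Step 6**
Reactants: 11 (1S)-1-[(1S,6S)-6-(acetyloxy)-1,3-dimethyl-2-oxocyclohex-3-en-1-yl]-4-methylpent-4-en-1-yl propanoate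
Product: 12 (1S)-1-[(1S,3S,4S,6S)-4-(acetyloxy)-1,3-dimethyl-2-oxo-7-oxabicyclo[4.1.0]heptan-3-yl]-4-methylpent-4-en-1-yl propanoate
Conditions: t-BuOOH, DBU, CH2Cl2, 0 → 25 °C
Reagents that add atoms: tert-butyl hydroperoxide, CC(C)(C)OO
Why: Weitz–Scheffer nucleophilic epoxidation of the enone, in which the peroxide anion adds to the β-carbon anti to the C14 acetate (as in carvone epoxidation), gives the epoxide trans to the acetate.

**Step 7**
Reactants: 12 (1S)-1-[(1S,3S,4S,6S)-4-(acetyloxy)-1,3-dimethyl-2-oxo-7-oxabicyclo[4.1.0]heptan-3-yl]-4-methylpent-4-en-1-yl propanoate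
Product: 13 (1S)-1-[(1S,4S,6S)-6-(acetyloxy)-4-hydroxy-1,3-dimethylcyclohex-2-en-1-yl]-4-methylpent-4-en-1-yl propanoate
Conditions: N2H4·H2O, AcOH (cat.), MeOH, 0 → 25 °C
Reagents that add atoms: none
Why: Wharton transposition, in which the epoxy hydrazone fragments with loss of N2, gives the transposed allylic alcohol with the C12–O configuration retained and the double bond at C10=C11.

**Step 8**
Reactants: 13 (1S)-1-[(1S,4S,6S)-6-(acetyloxy)-4-hydroxy-1,3-dimethylcyclohex-2-en-1-yl]-4-methylpent-4-en-1-yl propanoate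
Product: 15 (1S)-1-[(1S,2S,6S)-6-(acetyloxy)-1,3-dimethyl-2-(2-oxoethyl)cyclohex-3-en-1-yl]-4-methylpent-4-en-1-yl propanoate, via allyl vinyl ether 14 (not isolated)
Conditions: ethyl vinyl ether, Pd(OCOCF3)2 (5 mol %), 4,7-diphenyl-1,10-phenanthroline, Et3N (cat.), 25 °C; evaporate; o-xylene, 180 °C (sealed tube)
Reagents that add atoms: ethyl vinyl ether, C=COCC
Why: Palladium-catalysed transfer vinylation followed by a thermal Claisen [3,3] rearrangement moves the CH2CHO unit suprafacially from the C12 oxygen to C10, which sets C10 (side chain trans to the C14 acetate, cis to the C1 methyl) and places the ring alkene at C11=C12.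

**Step 9**
Reactants: 16 tert-butyl 2-methyl-3-oxobutanoate
Product: 17 tert-butyl 2-diazopropanoate
Conditions: 4-acetamidobenzenesulfonyl azide, DBU, MeCN, 0 → 25 °C
Reagents that add atoms: 4-acetamidobenzenesulfonyl azide, CC(=O)Nc1ccc(cc1)S(=O)(=O)N=[N+]=[N-]
Why: Regitz deacylative diazo transfer to an α-methyl β-keto ester gives the α-diazo ester with loss of the acetyl group.

**Step 10**
Reactants: 15 (1S)-1-[(1S,2S,6S)-6-(acetyloxy)-1,3-dimethyl-2-(2-oxoethyl)cyclohex-3-en-1-yl]-4-methylpent-4-en-1-yl propanoate; 17 tert-butyl 2-diazopropanoate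
Product: 18 tert-butyl 4-[(1S,5S,6S)-5-(acetyloxy)-2,6-dimethyl-6-[(1S)-4-methyl-1-(propanoyloxy)pent-4-en-1-yl]cyclohex-2-en-1-yl]-2-methyl-3-oxobutanoate
Conditions: Sc(OTf)3 (5 mol %), CH2Cl2, −20 → 25 °C
Reagents that add atoms: none
Why: Roskamp homologation, in which the diazo ester adds to the Lewis-acid-activated aldehyde and a 1,2-hydride shift expels N2, gives the α-methyl β-keto ester that carries C8, C17, the C17 methyl and C19.

**Step 11**
Reactants: 18 tert-butyl 4-[(1S,5S,6S)-5-(acetyloxy)-2,6-dimethyl-6-[(1S)-4-methyl-1-(propanoyloxy)pent-4-en-1-yl]cyclohex-2-en-1-yl]-2-methyl-3-oxobutanoate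
Product: 19 tert-butyl (2Z)-4-[(1S,5S,6S)-5-(acetyloxy)-2,6-dimethyl-6-[(1S)-4-methyl-1-(propanoyloxy)pent-4-en-1-yl]cyclohex-2-en-1-yl]-2-methyl-3-{[(trifluoromethyl)sulfonyl]oxy}but-2-enoate
Conditions: Tf2O, LiOTf, Et3N, CH2Cl2, 0 °C
Reagents that add atoms: trifluoromethanesulfonic anhydride, O=S(=O)(OS(=O)(=O)C(F)(F)F)C(F)(F)F
Why: The lithium-chelated (Z)-enolate of the β-keto ester is trapped on oxygen (stereoselective enol triflate formation), so the triflate is cis to the ester, the geometry needed for the later lactone.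

**Step 12**
Reactants: 19 the (Z)-enol triflate; 20 tributyl(propa-1,2-dien-1-yl)stannane
Product: 21 tert-butyl (2Z)-3-{[(1S,5S,6S)-5-(acetyloxy)-2,6-dimethyl-6-[(1S)-4-methyl-1-(propanoyloxy)pent-4-en-1-yl]cyclohex-2-en-1-yl]methyl}-2-methylhexa-2,4,5-trienoate
Conditions: Pd2(dba)3 (2.5 mol %), P(2-furyl)3 (10 mol %), LiCl, NMP, 25 °C
Reagents that add atoms: none
Why: Stille coupling with retention of the enol triflate geometry attaches the allenyl group (C7, C6 and a terminal CH2) cis to the ester.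

**Step 13**
Reactants: 21 the (Z)-vinylallene tert-butyl ester
Product: 22 (1S)-1-[(1S,2S,6S)-6-(acetyloxy)-2-{[(2R)-2-ethenyl-4-methyl-5-oxo-2,5-dihydrofuran-3-yl]methyl}-1,3-dimethylcyclohex-3-en-1-yl]-4-methylpent-4-en-1-yl propanoate
Conditions: [(R)-DTBM-SEGPHOS](AuCl)2 (2.5 mol %), AgNTf2 (5 mol %), CH2Cl2, −20 °C
Reagents that add atoms: none
Why: Proposed new method: a cationic chiral bis(phosphine)digold catalyst π-activates the allene, the cis tert-butyl ester carbonyl oxygen attacks the proximal allene carbon C7 anti to gold in a 5-exo mode, the alkoxyfuranium ion loses isobutene and the vinyl–gold bond is protonated, which forms the C7–O bond, closes the butenolide and sets C7 (R) by ligand control of the prochiral allene face (the ligand antipode that gives 7R is used); the closest known reactions are the gold-catalysed enantioselective cyclisations of γ-allenic acids and alcohols to 2-vinyl lactones and tetrahydrofurans and the gold-catalysed cyclisation of tert-butyl 2,3-allenoates to butenolides, neither shown on a conjugated (Z)-2-en-4,5-dienoate.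

**Step 14**
Reactants: 22 the 5-vinyl butenolide
Product: 23 target CNP0112230.1
Conditions: second-generation Hoveyda–Grubbs catalyst (15 mol %), 1,4-benzoquinone (30 mol %), toluene (0.5 mM), 100 °C
Reagents that add atoms: none
Why: Ring-closing metathesis between the C7 vinyl group and the 1,1-disubstituted alkene closes the ten-membered ring with loss of ethene, and the (Z)-trisubstituted C5=C6 alkene is the geometry the trans-fused, butenolide-annulated ring accommodates.

**Compound list**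
1 | (S)-(+)-carvone, (5S)-2-methyl-5-(prop-1-en-2-yl)cyclohex-2-en-1-one | CC1=CC[C@@H](CC1=O)C(C)=C | starting material
2 | lithium (3S)-6-methyl-3-(prop-1-en-2-yl)cyclohexa-1,5-dien-1-olate | [Li+].[O-]C1=C[C@@H](C(C)=C)CC=C1C | intermediate (not isolated)
3 | (5R,6Z)-6-(hydroxymethylidene)-2-methyl-5-(prop-1-en-2-yl)cyclohex-2-en-1-one | O/C=C1\C(=O)C(C)=CC[C@@H]1C(C)=C | intermediate
4 | (1R,6R)-1,3-dimethyl-2-oxo-6-(prop-1-en-2-yl)cyclohex-3-ene-1-carbaldehyde | O=C[C@@]1(C)[C@@H](C(C)=C)CC=C(C)C1=O | intermediate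
5 | (1R,6S)-6-(1-hydroperoxy-1-methoxyethyl)-1,3-dimethyl-2-oxocyclohex-3-ene-1-carbaldehyde (both epimers at the peroxy carbon) | O=C[C@@]1(C)[C@@H](C(C)(OC)OO)CC=C(C)C1=O | intermediate (not isolated)
6 | (1S,2R)-2-formyl-2,4-dimethyl-3-oxocyclohex-4-en-1-yl acetate | O=C[C@@]1(C)[C@@H](OC(C)=O)CC=C(C)C1=O | intermediate
7 | 4-bromo-2-methylbut-1-ene | C=C(C)CCBr | starting material
8 | (3-methylbut-3-en-1-yl)magnesium bromide | C=C(C)CC[Mg]Br | intermediate (not isolated)
9 | (3-methylbut-3-en-1-yl)tris(propan-2-olato)titanium | C=C(C)CC[Ti](OC(C)C)(OC(C)C)OC(C)C | intermediate (not isolated)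
10 | (1S,2S)-2-[(1S)-1-hydroxy-4-methylpent-4-en-1-yl]-2,4-dimethyl-3-oxocyclohex-4-en-1-yl acetate | O[C@@H](CCC(C)=C)[C@@]1(C)[C@@H](OC(C)=O)CC=C(C)C1=O | intermediate
11 | (1S)-1-[(1S,6S)-6-(acetyloxy)-1,3-dimethyl-2-oxocyclohex-3-en-1-yl]-4-methylpent-4-en-1-yl propanoate | CCC(=O)O[C@@H](CCC(C)=C)[C@@]1(C)[C@@H](OC(C)=O)CC=C(C)C1=O | intermediate
12 | (1S)-1-[(1S,3S,4S,6S)-4-(acetyloxy)-1,3-dimethyl-2-oxo-7-oxabicyclo[4.1.0]heptan-3-yl]-4-methylpent-4-en-1-yl propanoate (epoxide trans to the acetate) | CCC(=O)O[C@@H](CCC(C)=C)[C@@]1(C)[C@@H](OC(C)=O)C[C@@H]2O[C@]2(C)C1=O | intermediate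
13 | (1S)-1-[(1S,4S,6S)-6-(acetyloxy)-4-hydroxy-1,3-dimethylcyclohex-2-en-1-yl]-4-methylpent-4-en-1-yl propanoate | CCC(=O)O[C@@H](CCC(C)=C)[C@@]1(C)[C@@H](OC(C)=O)C[C@H](O)C(C)=C1 | intermediate
14 | (1S)-1-[(1S,4S,6S)-6-(acetyloxy)-4-(ethenyloxy)-1,3-dimethylcyclohex-2-en-1-yl]-4-methylpent-4-en-1-yl propanoate | CCC(=O)O[C@@H](CCC(C)=C)[C@@]1(C)[C@@H](OC(C)=O)C[C@H](OC=C)C(C)=C1 | intermediate (not isolated)
15 | (1S)-1-[(1S,2S,6S)-6-(acetyloxy)-1,3-dimethyl-2-(2-oxoethyl)cyclohex-3-en-1-yl]-4-methylpent-4-en-1-yl propanoate | CCC(=O)O[C@@H](CCC(C)=C)[C@@]1(C)[C@@H](OC(C)=O)CC=C(C)[C@@H]1CC=O | intermediate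
16 | tert-butyl 2-methyl-3-oxobutanoate | CC(=O)C(C)C(=O)OC(C)(C)C | starting material
17 | tert-butyl 2-diazopropanoate | CC(=[N+]=[N-])C(=O)OC(C)(C)C | intermediate
18 | tert-butyl 4-[(1S,5S,6S)-5-(acetyloxy)-2,6-dimethyl-6-[(1S)-4-methyl-1-(propanoyloxy)pent-4-en-1-yl]cyclohex-2-en-1-yl]-2-methyl-3-oxobutanoate (both epimers at the α-methyl carbon) | CCC(=O)O[C@@H](CCC(C)=C)[C@@]1(C)[C@@H](OC(C)=O)CC=C(C)[C@@H]1CC(=O)C(C)C(=O)OC(C)(C)C | intermediate
19 | tert-butyl (2Z)-4-[(1S,5S,6S)-5-(acetyloxy)-2,6-dimethyl-6-[(1S)-4-methyl-1-(propanoyloxy)pent-4-en-1-yl]cyclohex-2-en-1-yl]-2-methyl-3-{[(trifluoromethyl)sulfonyl]oxy}but-2-enoate | CCC(=O)O[C@@H](CCC(C)=C)[C@@]1(C)[C@@H](OC(C)=O)CC=C(C)[C@@H]1C/C(OS(=O)(=O)C(F)(F)F)=C(\C)C(=O)OC(C)(C)C | intermediate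
20 | tributyl(propa-1,2-dien-1-yl)stannane | C=C=C[Sn](CCCC)(CCCC)CCCC | starting material
21 | tert-butyl (2Z)-3-{[(1S,5S,6S)-5-(acetyloxy)-2,6-dimethyl-6-[(1S)-4-methyl-1-(propanoyloxy)pent-4-en-1-yl]cyclohex-2-en-1-yl]methyl}-2-methylhexa-2,4,5-trienoate | CCC(=O)O[C@@H](CCC(C)=C)[C@@]1(C)[C@@H](OC(C)=O)CC=C(C)[C@@H]1C/C(C=C=C)=C(\C)C(=O)OC(C)(C)C | intermediate
22 | (1S)-1-[(1S,2S,6S)-6-(acetyloxy)-2-{[(2R)-2-ethenyl-4-methyl-5-oxo-2,5-dihydrofuran-3-yl]methyl}-1,3-dimethylcyclohex-3-en-1-yl]-4-methylpent-4-en-1-yl propanoate | CCC(=O)O[C@@H](CCC(C)=C)[C@@]1(C)[C@@H](OC(C)=O)CC=C(C)[C@@H]1CC2=C(C)C(=O)O[C@@H]2C=C | intermediate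
23 | CNP0112230.1, (1S,2S,5Z,7R,10S,14S)-14-acetoxy-2-propanoyloxybriarane-5,8(17),11-triene 7,19-lactone (lactone C=O is C19 on C17, lactone O on C7) | CCC(=O)O[C@H]1CC/C(C)=C\[C@H]2OC(=O)C(C)=C2C[C@H]2C(C)=CC[C@H](OC(C)=O)[C@]12C | target

**Step count:** 14 steps in total; the longest linear sequence is 13 steps (steps 1–8 and 10–14); step 9 is a one-step side branch.

**The three steps most likely to fail**

Step 14 (metathesis closure of a ten-membered ring with a trisubstituted alkene; risks are dimerisation, migration of the vinyl group to a 5-ethylidene butenolide and E/Z control). The fallback sets out from 19 and comes back at 23, and closes the ring before the lactone exists. Stille coupling of 19 with allyltributylstannane (Pd2(dba)3, P(2-furyl)3, LiCl, NMP) gives the skipped dienoate tert-butyl (2E)-3-{[(1S,5S,6S)-5-(acetyloxy)-2,6-dimethyl-6-[(1S)-4-methyl-1-(propanoyloxy)pent-4-en-1-yl]cyclohex-2-en-1-yl]methyl}-2-methylhexa-2,5-dienoate F1. Ring-closing metathesis of the unhindered allyl terminus with the 1,1-disubstituted alkene (second-generation Grubbs catalyst, toluene, 80 °C) gives the lactone-free ten-membered ester tert-butyl (2E)-2-[(1S,2S,5Z,10S,14S)-14-(acetyloxy)-1,5,11-trimethyl-2-(propanoyloxy)bicyclo[8.4.0]tetradeca-5,11-dien-8-ylidene]propanoate F2. Wohl–Ziegler bromination (NBS, AIBN, PhCF3, 80 °C) at the doubly allylic C7 gives the bromide tert-butyl (2Z)-2-[(1S,2S,5Z,10S,14S)-14-(acetyloxy)-7-bromo-1,5,11-trimethyl-2-(propanoyloxy)bicyclo[8.4.0]tetradeca-5,11-dien-8-ylidene]propanoate F3. Silver-assisted lactonisation onto the cis tert-butyl ester (AgOTf, 2,6-di-tert-butyl-4-methylpyridine, CH2Cl2, 0 °C) then gives 23; C7 is set by the ring here, and an unwanted epimer is removed by chromatography.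

Step 13 (the new gold step; risks are a competing Nazarov-type cyclopentannulation of the vinylallene, propargyl/allenyl scrambling carried over from step 12 and the wrong facial sense). The fallback uses known chemistry, sets out from 19 and comes back at 22. A Nozaki–Hiyama–Kishi coupling of the enol triflate with acrolein (CrCl2, NiCl2 cat., DMF, 25 °C, with a chiral sulfonamide ligand for C7 control) gives the hydroxy ester tert-butyl (2Z,4R)-3-{[(1S,5S,6S)-5-(acetyloxy)-2,6-dimethyl-6-[(1S)-4-methyl-1-(propanoyloxy)pent-4-en-1-yl]cyclohex-2-en-1-yl]methyl}-4-hydroxy-2-methylhexa-2,5-dienoate F4. This lactonises on warming with camphorsulfonic acid in toluene to 22; the C7 epimer is separated if the ligand control is incomplete.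

Step 7 (Wharton reaction on a ketone flanked by a quaternary carbon and the epoxide carbon, next to two esters that hydrazine can attack). The fallback sets out from 12 and comes back at 13, and replaces the hydrazone by a radical fragmentation. Reduction (NaBH4, CeCl3·7H2O, MeOH, −20 °C) gives the epoxy alcohol (1S)-1-[4-(acetyloxy)-2-hydroxy-1,3-dimethyl-7-oxabicyclo[4.1.0]heptan-3-yl]-4-methylpent-4-en-1-yl propanoate (C=O of 12 reduced, either carbinol epimer, other centres as in 12) F5. 1,1′-Thiocarbonyldiimidazole with DMAP gives its O-(imidazol-1-ylthiocarbonyl) derivative F6. Bu3SnH and AIBN in toluene at 80 °C generate the carbinyl radical, which opens the epoxide and gives 13 with the C12–O configuration unchanged.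

**Further compounds**
F1 | step 14 | tert-butyl (2E)-3-{[(1S,5S,6S)-5-(acetyloxy)-2,6-dimethyl-6-[(1S)-4-methyl-1-(propanoyloxy)pent-4-en-1-yl]cyclohex-2-en-1-yl]methyl}-2-methylhexa-2,5-dienoate | CCC(=O)O[C@@H](CCC(C)=C)[C@@]1(C)[C@@H](OC(C)=O)CC=C(C)[C@@H]1C/C(CC=C)=C(\C)C(=O)OC(C)(C)C
F2 | step 14 | tert-butyl (2E)-2-[(1S,2S,5Z,10S,14S)-14-(acetyloxy)-1,5,11-trimethyl-2-(propanoyloxy)bicyclo[8.4.0]tetradeca-5,11-dien-8-ylidene]propanoate | CCC(=O)O[C@H]1CC/C(C)=C\C/C(=C(/C)C(=O)OC(C)(C)C)C[C@H]2C(C)=CC[C@H](OC(C)=O)[C@]12C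
F3 | step 14 | tert-butyl (2Z)-2-[(1S,2S,5Z,10S,14S)-14-(acetyloxy)-7-bromo-1,5,11-trimethyl-2-(propanoyloxy)bicyclo[8.4.0]tetradeca-5,11-dien-8-ylidene]propanoate (both C7 epimers) | CCC(=O)O[C@H]1CC/C(C)=C\C(Br)/C(=C(/C)C(=O)OC(C)(C)C)C[C@H]2C(C)=CC[C@H](OC(C)=O)[C@]12C
F4 | step 13 | tert-butyl (2Z,4R)-3-{[(1S,5S,6S)-5-(acetyloxy)-2,6-dimethyl-6-[(1S)-4-methyl-1-(propanoyloxy)pent-4-en-1-yl]cyclohex-2-en-1-yl]methyl}-4-hydroxy-2-methylhexa-2,5-dienoate | CCC(=O)O[C@@H](CCC(C)=C)[C@@]1(C)[C@@H](OC(C)=O)CC=C(C)[C@@H]1C/C(=C(\C)C(=O)OC(C)(C)C)[C@H](O)C=C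
F5 | step 7 | (1S)-1-[4-(acetyloxy)-2-hydroxy-1,3-dimethyl-7-oxabicyclo[4.1.0]heptan-3-yl]-4-methylpent-4-en-1-yl propanoate (carbinol epimers, other centres as in 12) | CCC(=O)O[C@@H](CCC(C)=C)[C@@]1(C)[C@@H](OC(C)=O)C[C@@H]2O[C@]2(C)C1O
F6 | step 7 | O-(imidazol-1-ylthiocarbonyl) derivative of F5 | CCC(=O)O[C@@H](CCC(C)=C)[C@@]1(C)[C@@H](OC(C)=O)C[C@@H]2O[C@]2(C)C1OC(=S)n3ccnc3
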